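The ten-membered ring is not closed end to end but released from a carvone-derived cyclohexane. In the target, C5 (ketone) and C10 (carbinol) are 1,6-transannular with oxygen on the adjacent C9; reconnecting C5–C10 gives a decalin carrying a Grob retron, and ring atoms C5–C10 with the C10 methyl and the C7 three-carbon branch map onto carvone. In one operation SmI2 joins C4 to C5 (Barbier), sets C4, and the resulting alkoxide cleaves C5–C10 to give the Z-C9=C10 cyclodecenone. The precursor is a 2-(4-iodopentyl)-2-methylcyclohexanone with an equatorial C9 mesylate cis to the side chain, a C8 silyl ether and a C7 (silyloxy)isopropenyl group.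

Key step: step 13

Remarks on the chemistry (assumptions):
- Atom numbers are those of the target: C1–C10 ring, C11 lactone α-carbon, C12 lactone carbonyl carbon, C13 exo-methylene, C14 methyl on C10, C15 methyl on C4.
- Racemic 1,4-dihalopentane is used, so 14–17 are mixtures of the two epimers at the iodide-bearing carbon. That centre is written without a descriptor and is erased in step 13.
- The C7 branch is carried with C12 already oxygenated and TBDPS-protected; the carbon skeleton of the key-step precursor and product is unchanged. The only C–H oxidation is therefore done on carvone, and the exocyclic alkene is deactivated during the directed osmylation.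
- 9 and 10 are written as their conjugated enol and ene-hydrazine tautomers. C5/C10 of 7 and 8, the hydrazone C=N geometry and the lactol carbon of 25 are left undefined because they are lost or irrelevant.
- The SMILES strings define all configurations.

Step 1
Reactants: 1 (R)-carvone
Product: 2 (R)-10-hydroxycarvone, (5R)-5-(3-hydroxyprop-1-en-2-yl)-2-methylcyclohex-2-en-1-one
Conditions: SeO2 (0.3 equiv), t-BuOOH (2 equiv), salicylic acid (cat.), CH2Cl2, rt
Reagents that add atoms: tert-butyl hydroperoxide, CC(C)(C)OO (oxygen relayed by catalytic selenium dioxide, O=[Se]=O)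
Why: SeO2/TBHP allylic oxidation (ene reaction, then [2,3]-sigmatropic shift) should functionalise the methyl group of the electron-rich isopropenyl unit and spare the electron-poor enone, so that C12 is oxygenated on cheap material; no stereocentre is formed.

Step 2
Reactants: 2 (R)-10-hydroxycarvone
Product: 3 (R)-10-(tert-butyldiphenylsilyloxy)carvone
Conditions: TBDPSCl, imidazole, CH2Cl2, 0 °C to rt
Reagents that add atoms: tert-butyldiphenylsilyl chloride, CC(C)(C)[Si](Cl)(c1ccccc1)c1ccccc1
Why: Routine silylation of a primary allylic alcohol; TBDPS should survive every later step, outlast the acid-fluoride removal of the secondary TBS ether in step 14, and shield and deactivate the exocyclic alkene in step 15.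

Step 3
Reactants: 3 (R)-10-(tert-butyldiphenylsilyloxy)carvone
Product: 5 (5S,6S)-6-hydroxy-5-[3-(tert-butyldiphenylsilyloxy)prop-1-en-2-yl]-2-methylcyclohex-2-en-1-one (C8–OH trans to the C7 branch), via lithium cross-conjugated dienolate 4 (not isolated)
Conditions: LDA, THF, −78 °C; then 2-(phenylsulfonyl)-3-phenyloxaziridine, −78 °C; aq. NH4Cl
Reagents that add atoms: 2-(phenylsulfonyl)-3-phenyloxaziridine (Davis oxaziridine), O=S(=O)(c1ccccc1)N1OC1c1ccccc1
Why: Kinetic α′-deprotonation gives the cross-conjugated dienolate, and Davis enolate hydroxylation should deliver oxygen to C8 on the face anti to the adjacent C7 substituent, which sets C8 trans to the C7 branch by substrate control (any cis epimer is removed by chromatography).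

Step 4
Reactants: 5 trans-6-hydroxy enone
Product: 6 (5S,6S)-6-(tert-butyldimethylsilyloxy)-5-[3-(tert-butyldiphenylsilyloxy)prop-1-en-2-yl]-2-methylcyclohex-2-en-1-one
Conditions: TBSCl, imidazole, DMF, rt
Reagents that add atoms: tert-butyldimethylsilyl chloride, CC(C)(C)[Si](C)(C)Cl
Why: Routine silylation of the secondary α-hydroxy ketone under non-enolising conditions, which keeps the C8 configuration.

Step 5
Reactants: 6 bis-silyl enone
Product: 8 β-hydroxy ketone (hydroxyl on C5, ketone at C9; C5 and C10 undefined), via β-boryl ketone 7 (not isolated)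
Conditions: B2pin2 (1.1 equiv), CuCl (5 mol%), Xantphos (5 mol%), NaOt-Bu (10 mol%), MeOH (2 equiv), THF, rt; then NaBO3·4H2O, THF/H2O, rt
Reagents that add atoms: sodium perborate, [Na+].[O-]OB=O (oxygen on C5); bis(pinacolato)diboron, CC1(C)OB(OC1(C)C)B1OC(C)(C)C(C)(C)O1 (boron and pinacol appear only in intermediate 7)
Why: Copper-catalysed conjugate borylation should place boron on the enone β-carbon C5 without touching the isolated alkene, and perborate oxidation converts C–B into C–OH with retention; the configurations at C5 and C10 are irrelevant because both centres become sp2 in steps 6 and 7.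

Step 6
Reactants: 8 β-hydroxy ketone
Product: 9 4-(tert-butyldimethylsilyloxy)-2-methyl-5-[3-(tert-butyldiphenylsilyloxy)prop-1-en-2-yl]cyclohexane-1,3-dione (C5/C9 dione, drawn as the C5 enol)
Conditions: IBX, EtOAc, 75 °C
Reagents that add atoms: none
Why: IBX in hot ethyl acetate is a reliable oxidation of β-hydroxy ketones to 1,3-diones that should stop at the dione and tolerate the silyl ethers and the alkene.

Step 7
Reactants: 9 1,3-dione
Product: 10 ene-hydrazine (vinylogous hydrazide: 2,2-dimethylhydrazinyl group on C5, C5=C10, ketone at C9)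
Conditions: Me2NNH2 (1.5 equiv), AcOH (cat.), toluene, 4 Å MS, 50 °C
Reagents that add atoms: N,N-dimethylhydrazine, CN(C)N
Why: Condensation of the dione with N,N-dimethylhydrazine should occur at the C5 carbonyl, the one remote from the bulky C8 silyloxy group (as in enol-ether and enaminone formation from 4-substituted cyclohexane-1,3-diones), which differentiates C5 from C9 and prepares a carbon nucleophile at C10.

Step 8
Reactants: 11 1,4-dibromopentane (racemic)
Product: 12 1,4-diiodopentane (racemic)
Conditions: NaI (4 equiv), acetone, reflux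
Reagents that add atoms: sodium iodide, [Na+].[I-]
Why: Finkelstein halide exchange (SN2, driven by precipitation of NaBr) should convert both C–Br bonds; the configuration of the secondary carbon is irrelevant.

Step 9
Reactants: 10 ene-hydrazine; 12 1,4-diiodopentane
Product: 14 keto dimethylhydrazone with quaternary C10 (C9 ketone, C5 hydrazone, 4-iodopentyl chain on C10 cis to the C7 branch and trans to C8–OTBS), via potassium aza-enolate 13 (not isolated)
Conditions: KH (1.0 equiv), THF, 0 °C; then 12 (3 equiv), 0 °C to rt
Reagents that add atoms: none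
Why: C-alkylation of the potassium aza-enolate of a 1,3-dione mono(dimethylhydrazone) with an unactivated primary iodide is the known remedy for the O-alkylation of 2-methylcyclohexane-1,3-diones; the primary C–I should react in preference to the secondary one, and the electrophile should enter axially on the chair-like transition state with equatorial C7 and C8 substituents, on the face anti to the C8 silyloxy group, which sets the quaternary centre C10.

Step 10
Reactants: 14 keto dimethylhydrazone
Product: 15 hydroxy hydrazone (C9–OH equatorial, trans to C8–OTBS, cis to the side chain)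
Conditions: NaBH4, CeCl3·7H2O, MeOH/THF, −40 to 0 °C
Reagents that add atoms: none
Why: Borohydride (Luche-type) reduction should touch only the C9 ketone because C5 is masked as the hydrazone, and axial hydride attack on the chair with equatorial C7/C8 substituents (the axial side chain on C10 blocks the other trajectory) gives the equatorial C9 alcohol; low temperature and cerium chloride suppress 1,2-silyl migration.

Step 11
Reactants: 15 hydroxy hydrazone
Product: 16 mesyloxy hydrazone (C9–OMs)
Conditions: Ms2O, DMAP (cat.), pyridine, CH2Cl2, 0 °C to rt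
Reagents that add atoms: methanesulfonic anhydride, CS(=O)(=O)OS(C)(=O)=O
Why: Sulfonylation of the hindered secondary alcohol with the anhydride under DMAP catalysis proceeds with retention at C9, and with C5 still a hydrazone neither retro-aldol cleavage nor premature fragmentation can occur.

Step 12
Reactants: 16 mesyloxy hydrazone
Product: 17 iodo keto mesylate (key-step precursor: C5 ketone; C7 branch, C8–OTBS and C9–OMs all-trans and equatorial; side chain on C10 cis to C9–OMs; C10 methyl trans to it)
Conditions: Cu(OAc)2·H2O (2 equiv), THF/H2O (1:1), rt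
Reagents that add atoms: water, O
Why: Copper(II)-promoted hydrolysis of the N,N-dimethylhydrazone under neutral aqueous conditions should release the C5 ketone without disturbing the mesylate, the secondary iodide or the silyl ethers, and because C10 is quaternary the β-mesyloxy ketone cannot eliminate.

Step 13
Reactants: 17 iodo keto mesylate
Product: 19 (Z)-cyclodecenone (C5 ketone, Z-C9=C10, C4 methyl, C8–OTBS, C7 (silyloxy)isopropenyl), via samarium(III) alkoxide of the cis-decalin 18 (not isolated)
Conditions: SmI2 (2.5 equiv), HMPA (10 equiv), THF (0.01 M), −78 °C to rt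
Reagents that add atoms: none
Why: SmI2/HMPA reduces the secondary C–I bond (either epimer) through the radical to an alkylsamarium(III), which adds to the C5 ketone to form C4–C5 and the cis-fused decalin alkoxide 18; this alkoxide then pushes electrons into C5, the shared C5–C10 bond breaks and the antiperiplanar C9 mesylate leaves (Grob fragmentation), unveiling the C5 ketone and the C9=C10 alkene. The closest known reaction type is the SmI2-promoted intramolecular Barbier cyclisation/Grob fragmentation of iodoalkyl β-mesyloxy ketones to eight- to ten-membered cycloalkenones. The transient six-membered ring (C10–C1–C2–C3–C4–C5) closes 6-exo-trig on the carbonyl, whereas the ten-membered ring is not closed end to end but appears by scission of the bond common to the two six-membered rings (four-carbon ring expansion). C4, the only new stereocentre, is set in the chair-like addition transition state with its methyl group equatorial, because an axial methyl would be 1,3-diaxial to the C10 methyl group, and this corresponds to (4R) as in the target; the configuration of the iodide is lost at the radical/organosamarium stage. The step needs the Z alkene and fragmentation instead of elimination or simple reduction: the chair with the C7, C8 and C9 substituents all equatorial holds C9–OMs antiperiplanar to C5–C10 and the side chain axial on C10 (cis to the mesylate), so C8 and C1 end up cis on the alkene, and the quaternary C10 rules out β-elimination of the mesylate. The iodide is reduced faster than the dialkyl ketone, and the silyl ethers and the exocyclic alkene are inert to SmI2, so C7 and C8 pass through unchanged.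

Step 14
Reactants: 19 (Z)-cyclodecenone
Product: 20 C8 allylic alcohol (TBDPS ether retained)
Conditions: HF·pyridine, pyridine, THF, 0 °C
Reagents that add atoms: none
Why: Acidic fluoride should cleave the secondary TBS ether much faster than the primary TBDPS ether and, being non-basic, should not epimerise C4 next to the ketone.

Step 15
Reactants: 20 C8 allylic alcohol
Product: 22 8,9,10-triol (C9 and C10 hydroxyls cis to each other and syn to C8–OH), via TMEDA-chelated osmate(VI) ester 21 (not isolated)
Conditions: OsO4 (1.05 equiv), TMEDA (1.1 equiv), CH2Cl2, −78 °C; then aq. Na2SO3, THF, 50 °C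
Reagents that add atoms: osmium tetroxide, O=[Os](=O)(=O)=O
Why: Hydrogen-bond-directed dihydroxylation: the OsO4·TMEDA complex is bound by the C8 hydroxyl and should add to the outer face of the Z-C9=C10 alkene on the side of that hydroxyl (C8–H eclipsing the alkene to avoid A(1,3) strain), so syn addition sets C9 and C10 with the 8,9-syn, 9,10-cis relationship of the target, while the exocyclic 1,1-disubstituted alkene is slowed by its allylic silyloxy group and the bulky TBDPS ether.

Step 16
Reactants: 22 8,9,10-triol
Product: 23 8,9,10,12-tetraol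
Conditions: TBAF, AcOH (1:1), THF, rt
Reagents that add atoms: none
Why: Fluoride cleavage of the primary TBDPS ether, buffered with acetic acid so that C4 is not epimerised.

Step 17
Reactants: 23 tetraol
Product: 26 hydroxy lactone (9-O-deacyl ineupatorolide A), via enal 24 (not isolated), via lactol 25 (not isolated)
Conditions: TEMPO (0.2 equiv), PhI(OAc)2 (2.5 equiv), CH2Cl2, rt
Reagents that add atoms: none
Why: TEMPO/PhI(OAc)2 should oxidise only the primary allylic alcohol to the enal, which is trapped by the neighbouring C8 hydroxyl as the five-membered lactol and oxidised on to the γ-lactone (oxidative lactonisation of a 2-methylene-1,4-diol); secondary and tertiary hydroxyls react far more slowly, and five-membered closure on O8 is preferred to six-membered closure on O9.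

Step 18
Reactants: 26 hydroxy lactone; 27 (R)-2-methylbutanoic acid
Product: 29 ineupatorolide A, via mixed anhydride 28 (not isolated)
Conditions: 27, 2,4,6-trichlorobenzoyl chloride, Et3N, toluene, rt; then 26, DMAP, toluene, rt
Reagents that add atoms: none
Why: Yamaguchi esterification: the mixed anhydride of the α-branched acid should acylate the only secondary hydroxyl (C9), the tertiary C10 hydroxyl being unreactive, and the α-stereocentre of a simple alkanoic acid does not racemise under these conditions.

Compound list
1 | (R)-carvone | CC1=CC[C@H](CC1=O)C(C)=C | starting material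
2 | (R)-10-hydroxycarvone | CC1=CC[C@H](CC1=O)C(=C)CO | intermediate
3 | (R)-10-(tert-butyldiphenylsilyloxy)carvone | CC1=CC[C@H](CC1=O)C(=C)CO[Si](c2ccccc2)(c2ccccc2)C(C)(C)C | intermediate
4 | lithium cross-conjugated dienolate of 3 | C1C[C@@H](C(=C)CO[Si](c2ccccc2)(c2ccccc2)C(C)(C)C)C=C(O[Li])C(C)=1 | intermediate (not isolated)
5 | (5S,6S)-6-hydroxy enone (C8–OH trans to C7 branch) | C1C[C@@H](C(=C)CO[Si](c2ccccc2)(c2ccccc2)C(C)(C)C)[C@H](O)C(=O)C(C)=1 | intermediate
6 | (5S,6S)-6-TBSO enone | C1C[C@@H](C(=C)CO[Si](c2ccccc2)(c2ccccc2)C(C)(C)C)[C@H](O[Si](C)(C)C(C)(C)C)C(=O)C(C)=1 | intermediate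
7 | β-boryl ketone (Bpin on C5) | C1(B2OC(C)(C)C(C)(C)O2)C[C@@H](C(=C)CO[Si](c3ccccc3)(c3ccccc3)C(C)(C)C)[C@H](O[Si](C)(C)C(C)(C)C)C(=O)C1C | intermediate (not isolated)
8 | β-hydroxy ketone (OH on C5) | OC1C[C@@H](C(=C)CO[Si](c2ccccc2)(c2ccccc2)C(C)(C)C)[C@H](O[Si](C)(C)C(C)(C)C)C(=O)C1C | intermediate
9 | 2-methyl-1,3-dione (enol form) | OC=1C[C@@H](C(=C)CO[Si](c2ccccc2)(c2ccccc2)C(C)(C)C)[C@H](O[Si](C)(C)C(C)(C)C)C(=O)C=1C | intermediate
10 | C5 ene-hydrazine (vinylogous hydrazide) | CN(C)NC=1C[C@@H](C(=C)CO[Si](c2ccccc2)(c2ccccc2)C(C)(C)C)[C@H](O[Si](C)(C)C(C)(C)C)C(=O)C=1C | intermediate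
11 | 1,4-dibromopentane (racemic) | CC(Br)CCCBr | starting material
12 | 1,4-diiodopentane (racemic) | CC(I)CCCI | intermediate
13 | potassium aza-enolate of 10 | CN(C)N=C1C[C@@H](C(=C)CO[Si](c2ccccc2)(c2ccccc2)C(C)(C)C)[C@H](O[Si](C)(C)C(C)(C)C)C(O[K])=C1C | intermediate (not isolated)
14 | C10-alkylated keto dimethylhydrazone | CN(C)N=C1C[C@@H](C(=C)CO[Si](c2ccccc2)(c2ccccc2)C(C)(C)C)[C@H](O[Si](C)(C)C(C)(C)C)C(=O)[C@@]1(C)CCCC(C)I | intermediate
15 | C9 hydroxy hydrazone | CN(C)N=C1C[C@@H](C(=C)CO[Si](c2ccccc2)(c2ccccc2)C(C)(C)C)[C@H](O[Si](C)(C)C(C)(C)C)[C@@H](O)[C@@]1(C)CCCC(C)I | intermediate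
16 | C9 mesyloxy hydrazone | CN(C)N=C1C[C@@H](C(=C)CO[Si](c2ccccc2)(c2ccccc2)C(C)(C)C)[C@H](O[Si](C)(C)C(C)(C)C)[C@@H](OS(C)(=O)=O)[C@@]1(C)CCCC(C)I | intermediate
17 | iodo keto mesylate (key-step precursor) | O=C1C[C@@H](C(=C)CO[Si](c2ccccc2)(c2ccccc2)C(C)(C)C)[C@H](O[Si](C)(C)C(C)(C)C)[C@@H](OS(C)(=O)=O)[C@@]1(C)CCCC(C)I | intermediate
18 | samarium(III) alkoxide of the cis-decalin | I[Sm](I)O[C@]12C[C@@H](C(=C)CO[Si](c3ccccc3)(c3ccccc3)C(C)(C)C)[C@H](O[Si](C)(C)C(C)(C)C)[C@@H](OS(C)(=O)=O)[C@@]1(C)CCC[C@H]2C | intermediate (not isolated)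
19 | (Z)-cyclodecenone (key-step product) | CC(C)(C)[Si](C)(C)O[C@@H]1/C=C(C)\CCC[C@@H](C)C(=O)C[C@H]1C(=C)CO[Si](c2ccccc2)(c2ccccc2)C(C)(C)C | intermediate
20 | C8 allylic alcohol | O[C@@H]1/C=C(C)\CCC[C@@H](C)C(=O)C[C@H]1C(=C)CO[Si](c2ccccc2)(c2ccccc2)C(C)(C)C | intermediate
21 | 9,10-osmate(VI) ester, TMEDA complex | O[C@@H]1[C@H]2O[Os](=O)(=O)O[C@@]2(C)CCC[C@@H](C)C(=O)C[C@H]1C(=C)CO[Si](c3ccccc3)(c3ccccc3)C(C)(C)C.CN(C)CCN(C)C | intermediate (not isolated)
22 | 8,9,10-triol, 12-O-TBDPS | O[C@@H]1[C@@H](O)[C@@](C)(O)CCC[C@@H](C)C(=O)C[C@H]1C(=C)CO[Si](c2ccccc2)(c2ccccc2)C(C)(C)C | intermediate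
23 | 8,9,10,12-tetraol | O[C@@H]1[C@@H](O)[C@@](C)(O)CCC[C@@H](C)C(=O)C[C@H]1C(=C)CO | intermediate
24 | enal (C12 aldehyde) | O[C@@H]1[C@@H](O)[C@@](C)(O)CCC[C@@H](C)C(=O)C[C@H]1C(=C)C=O | intermediate (not isolated)
25 | 8,12-lactol | C=C1C(O)O[C@@H]2[C@@H](O)[C@@](C)(O)CCC[C@@H](C)C(=O)C[C@@H]12 | intermediate (not isolated)
26 | hydroxy lactone (9-O-deacyl ineupatorolide A) | C=C1C(=O)O[C@@H]2[C@@H](O)[C@@](C)(O)CCC[C@@H](C)C(=O)C[C@@H]12 | intermediate
27 | (R)-2-methylbutanoic acid | CC[C@@H](C)C(O)=O | starting material
28 | (R)-2-methylbutanoic 2,4,6-trichlorobenzoic anhydride | CC[C@@H](C)C(=O)OC(=O)c1c(Cl)cc(Cl)cc1Cl | intermediate (not isolated)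
29 | ineupatorolide A, (4R,7S,8S,9R,10S) with (R)-2-methylbutanoate on O9 | C=C1C(=O)O[C@@H]2[C@@H](OC(=O)[C@H](C)CC)[C@@](C)(O)CCC[C@@H](C)C(=O)C[C@@H]12 | target

Total step count: 18. Longest linear sequence: 17 (steps 1–7 and 9–18; step 8 prepares the alkylating agent).

Steps most likely to fail

Step 13 (key step). The alkylsamarium may be protonated, or the C–I bond simply reduced, before it adds to C5. The alkoxide may also fail to fragment cleanly in the same pot. The fallback separates ring closure from fragmentation (Barbier cyclisation, then a classical Wharton fragmentation). It sets out from hydroxy hydrazone 15. The C9 hydroxyl is silylated (TESOTf, 2,6-lutidine) to the C9 triethylsilyl ether hydrazone F1, and the hydrazone is hydrolysed (Cu(OAc)2, THF/H2O) to the iodo ketone C9 triethylsilyl ether F2. SmI2/HMPA then effects only the Barbier cyclisation to the cis-decalin-5-ol F3, which can be isolated because no nucleofuge is present. Selective removal of the TES group (PPTS, MeOH, 0 °C) should give the cis-decalin-5,9-diol F4. The secondary C9 hydroxyl alone is mesylated (Ms2O, pyridine) to the diol monomesylate F5. KOt-Bu in THF then fragments the tertiary alkoxide to cyclodecenone 19, where the fallback rejoins the route.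

Step 9 (C10 alkylation). Facial selectivity at C10 may be poor, since substrate control by the C8 silyloxy group could be weak, and some N- or O-alkylation may remain. The fallback uses auxiliary control in place of substrate control (SAMP-hydrazone alkylation). It sets out from dione 9, which is condensed with (S)-1-amino-2-(methoxymethyl)pyrrolidine (the R antipode if that proves to be the matched one) to give the chiral ene-hydrazine F6. Its lithium aza-enolate (LDA, THF, −78 °C) has lithium chelated by the methoxymethyl arm and one face of C10 blocked by the pyrrolidine. Alkylation with diiodide 12 should give the chiral keto hydrazone F7. The same reduction (NaBH4/CeCl3) and mesylation (Ms2O/DMAP) give the hydroxy hydrazone F8 and the mesyloxy hydrazone F9. Mild cleavage of the auxiliary (saturated aqueous oxalic acid/Et2O) delivers iodo keto mesylate 17, where the fallback rejoins the route.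

Step 15 (directed dihydroxylation). Chemoselectivity may be lost through attack on the exocyclic alkene. Facial selectivity may be lost if the C8 hydroxyl is tied up as a transannular hemiketal with the C5 ketone. The fallback changes the order of events, so that the exocyclic alkene is electronically deactivated and the face is set by ring conformation, not by hydrogen bonding. It sets out from allylic alcohol 20. The TBDPS group is removed first (TBAF/AcOH) to give the 8,12-diol F10. Oxidative lactonisation (TEMPO, PhI(OAc)2) gives the α-methylene lactone with the Z ring alkene F11, whose exocyclic alkene is now electron-poor. Catalytic OsO4/NMO should then dihydroxylate only the electron-rich C9=C10 alkene from the outer face of the Z-cyclodecene, which in the A(1,3)-minimised conformer is the face bearing O8. This gives hydroxy lactone 26, where the fallback rejoins the route.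

Further compounds
F1 | step 13 | C9 triethylsilyl ether hydrazone | CN(C)N=C1C[C@@H](C(=C)CO[Si](c2ccccc2)(c2ccccc2)C(C)(C)C)[C@H](O[Si](C)(C)C(C)(C)C)[C@@H](O[Si](CC)(CC)CC)[C@@]1(C)CCCC(C)I
F2 | step 13 | iodo ketone C9 triethylsilyl ether | O=C1C[C@@H](C(=C)CO[Si](c2ccccc2)(c2ccccc2)C(C)(C)C)[C@H](O[Si](C)(C)C(C)(C)C)[C@@H](O[Si](CC)(CC)CC)[C@@]1(C)CCCC(C)I
F3 | step 13 | cis-decalin-5-ol, C9 triethylsilyl ether | O[C@]12C[C@@H](C(=C)CO[Si](c3ccccc3)(c3ccccc3)C(C)(C)C)[C@H](O[Si](C)(C)C(C)(C)C)[C@@H](O[Si](CC)(CC)CC)[C@@]1(C)CCC[C@H]2C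
F4 | step 13 | cis-decalin-5,9-diol | O[C@]12C[C@@H](C(=C)CO[Si](c3ccccc3)(c3ccccc3)C(C)(C)C)[C@H](O[Si](C)(C)C(C)(C)C)[C@@H](O)[C@@]1(C)CCC[C@H]2C
F5 | step 13 | cis-decalin-5-ol 9-mesylate | O[C@]12C[C@@H](C(=C)CO[Si](c3ccccc3)(c3ccccc3)C(C)(C)C)[C@H](O[Si](C)(C)C(C)(C)C)[C@@H](OS(C)(=O)=O)[C@@]1(C)CCC[C@H]2C
F6 | step 9 | SAMP ene-hydrazine of dione 9 | COC[C@@H]1CCCN1NC=2C[C@@H](C(=C)CO[Si](c3ccccc3)(c3ccccc3)C(C)(C)C)[C@H](O[Si](C)(C)C(C)(C)C)C(=O)C=2C
F7 | step 9 | C10-alkylated keto SAMP-hydrazone | COC[C@@H]1CCCN1N=C2C[C@@H](C(=C)CO[Si](c3ccccc3)(c3ccccc3)C(C)(C)C)[C@H](O[Si](C)(C)C(C)(C)C)C(=O)[C@@]2(C)CCCC(C)I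
F8 | step 9 | C9 hydroxy SAMP-hydrazone | COC[C@@H]1CCCN1N=C2C[C@@H](C(=C)CO[Si](c3ccccc3)(c3ccccc3)C(C)(C)C)[C@H](O[Si](C)(C)C(C)(C)C)[C@@H](O)[C@@]2(C)CCCC(C)I
F9 | step 9 | C9 mesyloxy SAMP-hydrazone | COC[C@@H]1CCCN1N=C2C[C@@H](C(=C)CO[Si](c3ccccc3)(c3ccccc3)C(C)(C)C)[C@H](O[Si](C)(C)C(C)(C)C)[C@@H](OS(C)(=O)=O)[C@@]2(C)CCCC(C)I
F10 | step 15 | 8,12-diol of the (Z)-cyclodecenone | O[C@@H]1/C=C(C)\CCC[C@@H](C)C(=O)C[C@H]1C(=C)CO
F11 | step 15 | α-methylene lactone with Z-C9=C10 | C=C1C(=O)O[C@@H]2/C=C(C)\CCC[C@@H](C)C(=O)C[C@@H]12
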